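Numbering used below: carbamate-bearing CH2 = C1, carbinol carbon = C7, gem-dimethyl carbon = C8.

The target is cut once, between C7 and C8, into two achiral halves: a thiazole redox-active ester and a (Z)-dienyl aldehyde. Their union is the last step, needs no protecting group and sets the only stereocentre.
Enabling feature: C8 sits directly on C2 of the 1,3-thiazole ring, so C8–C2=N3 is a latent aza-enolate. A carboxyl group on C8 can leave as CO2, the tertiary radical is spread over C8, C2 and N3, N3 holds chromium, and the two equal methyl groups remove any enolate-geometry or second-stereocentre problem.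
Thiazole half: Hantzsch synthesis of the thiazole (the only ring, closed in step 2), heterobenzylic Suzuki–Miyaura coupling for the (E)-skipped diene, then ester to N-hydroxyphthalimide ester.
Aldehyde half: Markovnikov hydroiodination of a butynyl carbamate, Sonogashira coupling, cis-selective zinc semireduction for the (Z)-diene, Dess–Martin oxidation.

Key step: step 12

Assumption: the (S)-configured sulfonamide–oxazoline ligand is taken to leave the Si face of the chromium-bound aldehyde open to the new aza-enolate nucleophile (steric model in step 12); the mirror-image ligand from (R)-valinol is equally accessible if the sense of induction proves opposite.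

Step 1
Reactants: 1 ethyl 2-cyano-2-methylpropanoate
Product: 2 ethyl 3-amino-2,2-dimethyl-3-thioxopropanoate
Conditions: (EtO)2P(S)SH, H2O, dioxane, 80 °C
Reagents that add atoms: O,O-diethyl dithiophosphoric acid, CCOP(=S)(S)OCC
Why: Nitrile-to-thioamide conversion by addition of the dithiophosphoric acid S–H across C≡N and hydrolysis of the adduct should work because the geminal ester makes the hindered nitrile more electrophilic; no stereocentre is involved.

Step 2
Reactants: 2 ethyl 3-amino-2,2-dimethyl-3-thioxopropanoate + 3 1,3-dichloropropan-2-one
Product: 4 ethyl 2-[4-(chloromethyl)-1,3-thiazol-2-yl]-2-methylpropanoate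
Conditions: acetone, reflux
Reagents that add atoms: none
Why: In the Hantzsch thiazole synthesis, S-alkylation by one CH2Cl arm, attack of nitrogen on the ketone and dehydration give the aromatic 2,4-disubstituted ring; the symmetric dihaloketone leaves no regiochemical choice and its second CH2Cl arm stays as the handle at C4.

Step 3
Reactants: 5 pent-1-en-4-yne
Product: 6 2-[(1E)-penta-1,4-dien-1-yl]-4,4,5,5-tetramethyl-1,3,2-dioxaborolane
Conditions: HBpin, Cy2BH (5 mol %), neat, rt (5 in slight excess)
Reagents that add atoms: pinacolborane, B1OC(C)(C)C(C)(C)O1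
Why: In the dialkylborane-catalysed hydroboration with pinacolborane the terminal alkyne reacts much faster than the monosubstituted alkene, and the anti-Markovnikov syn addition sets the E geometry.

Step 4
Reactants: 4 ethyl 2-[4-(chloromethyl)-1,3-thiazol-2-yl]-2-methylpropanoate + 6 2-[(1E)-penta-1,4-dien-1-yl]-4,4,5,5-tetramethyl-1,3,2-dioxaborolane
Product: 7 ethyl 2-{4-[(2E)-hexa-2,5-dien-1-yl]-1,3-thiazol-2-yl}-2-methylpropanoate
Conditions: PdCl2(dppf) (5 mol %), K3PO4, THF/H2O, 60 °C
Reagents that add atoms: none
Why: In this sp3–sp2 Suzuki–Miyaura coupling the activated heterobenzylic chloride adds readily to zerovalent palladium, the alkenyl group is transferred with retention of the E geometry, and the hindered ester is left alone by the mild base.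

Step 5
Reactants: 7 ethyl 2-{4-[(2E)-hexa-2,5-dien-1-yl]-1,3-thiazol-2-yl}-2-methylpropanoate
Product: 8 2-{4-[(2E)-hexa-2,5-dien-1-yl]-1,3-thiazol-2-yl}-2-methylpropanoic acid
Conditions: LiOH, THF/MeOH/H2O, 40 °C; then cold 1 M HCl to pH 4, 0 °C; used without storage
Reagents that add atoms: lithium hydroxide, [Li+].[OH-]
Why: Ester saponification is helped by the electron-poor thiazole next to the carbonyl group; the carboxylate salt is stable, and the free acid is liberated cold so that loss of CO2 through its N-protonated zwitterion is held back.

Step 6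
Reactants: 8 2-{4-[(2E)-hexa-2,5-dien-1-yl]-1,3-thiazol-2-yl}-2-methylpropanoic acid
Product: 9 1,3-dioxoisoindolin-2-yl 2-{4-[(2E)-hexa-2,5-dien-1-yl]-1,3-thiazol-2-yl}-2-methylpropanoate
Conditions: N-hydroxyphthalimide, DIC, DMAP (10 mol %), CH2Cl2, 0 °C to rt
Reagents that add atoms: N-hydroxyphthalimide, O=C1c2ccccc2C(=O)N1O
Why: Steglich-type carbodiimide esterification is routine for alpha-quaternary acids, and the absence of an alpha-hydrogen shuts off ketene formation, so the redox-active ester should be a storable solid.

Step 7
Reactants: 10 but-3-yn-1-amine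
Product: 11 methyl but-3-yn-1-ylcarbamate
Conditions: ClCO2Me, aq NaOH, CH2Cl2, 0 °C
Reagents that add atoms: methyl chloroformate, COC(=O)Cl
Why: Schotten–Baumann N-acylation of a primary amine installs the methyl carbamate of the target at the outset.

Step 8
Reactants: 11 methyl but-3-yn-1-ylcarbamate
Product: 12 methyl (3-iodobut-3-en-1-yl)carbamate
Conditions: NaI, TMSCl, H2O (half an equivalent per TMSCl), MeCN, rt, dark
Reagents that add atoms: sodium iodide, [Na+].[I-]
Why: Markovnikov hydroiodination of a terminal alkyne by HI made in the flask puts iodine on the internal carbon and creates the 1,1-disubstituted alkene, while a methyl carbamate resists these conditions at room temperature.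

Step 9
Reactants: 12 methyl (3-iodobut-3-en-1-yl)carbamate + 13 but-3-yn-1-ol
Product: 14 methyl (7-hydroxy-3-methylidenehept-4-yn-1-yl)carbamate
Conditions: PdCl2(PPh3)2 (3 mol %), CuI (6 mol %), Et3N, THF, rt, degassed
Reagents that add atoms: none
Why: Sonogashira coupling of a reactive 2-iodoalk-1-ene with a terminal alkyne proceeds at room temperature and tolerates the free hydroxyl and carbamate N–H groups.

Step 10
Reactants: 14 methyl (7-hydroxy-3-methylidenehept-4-yn-1-yl)carbamate
Product: 15 methyl [(4Z)-7-hydroxy-3-methylidenehept-4-en-1-yl]carbamate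
Conditions: Zn dust activated with Cu(OAc)2 and AgNO3, MeOH/H2O, 40 °C
Reagents that add atoms: none
Why: Semireduction with the zinc–copper–silver couple attacks only conjugated alkynes, delivers both hydrogens cis to set the Z geometry, and stops at the diene.

Step 11
Reactants: 15 methyl [(4Z)-7-hydroxy-3-methylidenehept-4-en-1-yl]carbamate
Product: 16 methyl [(4Z)-3-methylidene-7-oxohept-4-en-1-yl]carbamate
Conditions: Dess–Martin periodinane, NaHCO3, CH2Cl2, 0 °C; filtration through a short silica pad, used at once
Reagents that add atoms: none
Why: Dess–Martin oxidation under bicarbonate buffer is fast, nearly neutral and free of amine base, the usual way to reach (Z)-beta,gamma-unsaturated aldehydes without double-bond migration.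

Step 12
Reactants: 9 1,3-dioxoisoindolin-2-yl 2-{4-[(2E)-hexa-2,5-dien-1-yl]-1,3-thiazol-2-yl}-2-methylpropanoate + 16 methyl [(4Z)-3-methylidene-7-oxohept-4-en-1-yl]carbamate
Product: 20 methyl N-[(4Z,7R)-7-hydroxy-8-{4-[(2E)-hexa-2,5-dien-1-yl]-1,3-thiazol-2-yl}-8-methyl-3-methylidenenon-4-en-1-yl]carbamate, via tertiary thiazolyl radical 17 (not isolated), via chromium aza-enolate 18 (not isolated), via trimethylsilyl ether 19 (not isolated)
Conditions: CrCl2 (15 mol %), N-{2-[(4S)-4-isopropyl-4,5-dihydro-1,3-oxazol-2-yl]-6-methylphenyl}methanesulfonamide (17 mol %), Et3N (17 mol %, precomplexation), TMSCl, Bu4NPF6, MeCN, undivided cell, Al anode, Ni-foam cathode, low constant current (cathode kept at the chromium couple), 0 °C, 16 added last as a cold solution; then dilute aq HCl/THF, 0 °C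
Reagents that add atoms: chlorotrimethylsilane, C[Si](C)(C)Cl (its Me3Si group is carried by 19 only and leaves again in the acidic work-up)
Why: Proposed new method: ligand-bound divalent chromium, regenerated at the cathode, gives one electron to the N-acyloxyphthalimide of 9, which loses phthalimide anion and CO2 to leave the tertiary radical 17, spread over C8, C2 and N3 of the thiazole; a second divalent chromium traps 17 as the N3-bound trivalent chromium aza-enolate 18, whose C8 terminus attacks the chromium-bound aldehyde 16, and TMSCl silylates the alkoxide to 19 and so frees the metal for the next cathodic turnover. The closest known reaction types are the chromium-electrocatalytic decarboxylative Nozaki–Hiyama–Kishi addition of redox-active esters to aldehydes, the CrCl2-mediated Reformatsky reaction of 2-bromo-2-methylpropanoyl compounds (which makes the same CMe2–CH(OH) bond through a heteroatom-bound chromium enolate) and asymmetric Nozaki–Hiyama–Kishi catalysis with sulfonamide–oxazoline ligands; what is new is their use on a tertiary alpha-azaaryl radical, and the loss of CO2 in the bond-forming event mirrors the decarboxylative Claisen condensation by which a polyketide synthase is presumed to forge this bond. No ring is closed: the only cyclic array is the six-membered chair transition state Cr–N3–C2–C8···C7–O, which falls apart as the thiazole regains its aromaticity. The one new stereocentre, C7, is under catalyst control: the isopropyl group of the oxazoline should shield the Re face of the bound aldehyde, whose chain lies equatorial, so that attack on the Si face gives 7R, and since C8 bears two methyl groups neither enolate geometry nor a second stereocentre comes into play. The step needs 1,2-addition to win over enolisation or double-bond migration of the beta,gamma-unsaturated aldehyde, over radical dimerisation and over attack through nitrogen; the low basicity of organochromium reagents, the capture of phthalimide anion by TMSCl, the birth of 17 in the bulk next to divalent chromium and the aromatisation gained only by C-attack secure these, while the carbamate N–H and the four C=C bonds are inert to trivalent organochromium species.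

Compound list
1 | ethyl 2-cyano-2-methylpropanoate | CCOC(=O)C(C)(C)C#N | starting material
2 | ethyl 3-amino-2,2-dimethyl-3-thioxopropanoate | CCOC(=O)C(C)(C)C(N)=S | intermediate
3 | 1,3-dichloropropan-2-one | ClCC(=O)CCl | starting material
4 | ethyl 2-[4-(chloromethyl)-1,3-thiazol-2-yl]-2-methylpropanoate | CCOC(=O)C(C)(C)c1nc(CCl)cs1 | intermediate
5 | pent-1-en-4-yne | C=CCC#C | starting material
6 | 2-[(1E)-penta-1,4-dien-1-yl]-4,4,5,5-tetramethyl-1,3,2-dioxaborolane | C=CC/C=C/B1OC(C)(C)C(C)(C)O1 | intermediate
7 | ethyl 2-{4-[(2E)-hexa-2,5-dien-1-yl]-1,3-thiazol-2-yl}-2-methylpropanoate | CCOC(=O)C(C)(C)c1nc(C/C=C/CC=C)cs1 | intermediate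
8 | 2-{4-[(2E)-hexa-2,5-dien-1-yl]-1,3-thiazol-2-yl}-2-methylpropanoic acid | OC(=O)C(C)(C)c1nc(C/C=C/CC=C)cs1 | intermediate
9 | 1,3-dioxoisoindolin-2-yl 2-{4-[(2E)-hexa-2,5-dien-1-yl]-1,3-thiazol-2-yl}-2-methylpropanoate | O=C(ON1C(=O)c2ccccc2C1=O)C(C)(C)c1nc(C/C=C/CC=C)cs1 | intermediate
10 | but-3-yn-1-amine | C#CCCN | starting material
11 | methyl but-3-yn-1-ylcarbamate | C#CCCNC(=O)OC | intermediate
12 | methyl (3-iodobut-3-en-1-yl)carbamate | C=C(I)CCNC(=O)OC | intermediate
13 | but-3-yn-1-ol | C#CCCO | starting material
14 | methyl (7-hydroxy-3-methylidenehept-4-yn-1-yl)carbamate | OCCC#CC(=C)CCNC(=O)OC | intermediate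
15 | methyl [(4Z)-7-hydroxy-3-methylidenehept-4-en-1-yl]carbamate | OCC/C=C\C(=C)CCNC(=O)OC | intermediate
16 | methyl [(4Z)-3-methylidene-7-oxohept-4-en-1-yl]carbamate | O=CC/C=C\C(=C)CCNC(=O)OC | intermediate
17 | 2-{4-[(2E)-hexa-2,5-dien-1-yl]-1,3-thiazol-2-yl}propan-2-yl radical | C[C](C)c1nc(C/C=C/CC=C)cs1 | intermediate
18 | N3-bound trivalent chromium aza-enolate of the 2-isopropylidene-2,3-dihydrothiazole, with chloride and the deprotonated (S)-ligand on the metal (dative oxazoline bond not drawn) | CC(C)=C1SC=C(C/C=C/CC=C)N1[Cr](Cl)N(S(C)(=O)=O)c1c(C)cccc1C1=N[C@@H](C(C)C)CO1 | intermediate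
19 | (7R)-O-trimethylsilyl derivative of the target | C=CC/C=C/Cc1csc(C(C)(C)[C@H](O[Si](C)(C)C)C/C=C\C(=C)CCNC(=O)OC)n1 | intermediate
20 | methyl N-[(4Z,7R)-7-hydroxy-8-{4-[(2E)-hexa-2,5-dien-1-yl]-1,3-thiazol-2-yl}-8-methyl-3-methylidenenon-4-en-1-yl]carbamate | C=CC/C=C/Cc1csc(C(C)(C)[C@H](O)C/C=C\C(=C)CCNC(=O)OC)n1 | target

Total step count: 12
Longest linear sequence: 6 steps (steps 1, 2, 4, 5, 6, 12, or equally steps 7 to 12)

Steps most likely to fail

1. Step 12 (proposed new method).
- What may go wrong: the hindered tertiary radical may escape capture by chromium and be lost through disproportionation or dimerisation. The untested nucleophile class may show poor facial selectivity. The aldehyde may suffer double-bond migration, or Lewis-acid-induced closure of its diene terminus onto the carbonyl group, before it is attacked.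
- Fallback (known chemistry only; sets out from 7 and 12, comes back at 20): the stereocentre is set by an asymmetric propargylation one bond further along the chain, and the carbamate half enters as the vinyl iodide. DIBAL-H in CH2Cl2 at −78 °C reduces 7 to 2-{4-[(2E)-hexa-2,5-dien-1-yl]-1,3-thiazol-2-yl}-2-methylpropanal F1. Allenylboronic acid pinacol ester with catalytic (R)-TRIP phosphoric acid in toluene at −20 °C should deliver the propargyl group to the Re face of the aldehyde and give (3R)-2-{4-[(2E)-hexa-2,5-dien-1-yl]-1,3-thiazol-2-yl}-2-methylhex-5-yn-3-ol F2. Sonogashira coupling of this alkyne with 12 (PdCl2(PPh3)2, CuI, Et3N, THF, rt) should give methyl N-[(7R)-7-hydroxy-8-{4-[(2E)-hexa-2,5-dien-1-yl]-1,3-thiazol-2-yl}-8-methyl-3-methylidenenon-4-yn-1-yl]carbamate F3. The zinc–copper–silver semireduction of step 10 then turns its conjugated alkyne into the (Z)-alkene of 20 and leaves the skipped diene alone.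

2. Step 11.
- What may go wrong: the C4=C5 double bond may migrate into conjugation with the new carbonyl group during oxidation, filtration or concentration, and the product may decay on contact with the acetic acid that the oxidant releases.
- Fallback (sets out from 12, comes back at 16): the aldehyde is released by a neutral glycol cleavage instead of an alcohol oxidation. Sonogashira coupling of 12 with purchased racemic pent-4-yne-1,2-diol (C#CCC(O)CO) under the conditions of step 9 should give methyl (7,8-dihydroxy-3-methylideneoct-4-yn-1-yl)carbamate F4. The semireduction of step 10 gives methyl [(4Z)-7,8-dihydroxy-3-methylideneoct-4-en-1-yl]carbamate F5. NaIO4 on silica gel in CH2Cl2 at 0 °C cleaves the diol, and simple filtration delivers a solution of 16 that goes straight into the cell.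

3. Step 4.
- What may go wrong: base- or palladium hydride-induced migration of the skipped diene into conjugation, protodeboronation of the dienylboronate, and hydrolysis of the heterobenzylic chloride in the aqueous medium.
- Fallback (sets out from 4 and 6, comes back at 7): the polarity of the two partners is reversed and the coupling is run without base or water. Iododeboronation of 6 (NaOH, then I2, THF, 0 °C, retention of geometry) gives (1E)-1-iodopenta-1,4-diene F6. Insertion of zinc dust into 4 in the presence of LiCl in THF gives {2-(1-ethoxy-2-methyl-1-oxopropan-2-yl)-1,3-thiazol-4-yl}methylzinc chloride F7. Negishi coupling of the two with Pd(PPh3)4 in THF at rt should give 7.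

Further compounds
F1 | step 12 | 2-{4-[(2E)-hexa-2,5-dien-1-yl]-1,3-thiazol-2-yl}-2-methylpropanal | O=CC(C)(C)c1nc(C/C=C/CC=C)cs1
F2 | step 12 | (3R)-2-{4-[(2E)-hexa-2,5-dien-1-yl]-1,3-thiazol-2-yl}-2-methylhex-5-yn-3-ol | C=CC/C=C/Cc1csc(C(C)(C)[C@H](O)CC#C)n1
F3 | step 12 | methyl N-[(7R)-7-hydroxy-8-{4-[(2E)-hexa-2,5-dien-1-yl]-1,3-thiazol-2-yl}-8-methyl-3-methylidenenon-4-yn-1-yl]carbamate | C=CC/C=C/Cc1csc(C(C)(C)[C@H](O)CC#CC(=C)CCNC(=O)OC)n1
F4 | step 11 | methyl (7,8-dihydroxy-3-methylideneoct-4-yn-1-yl)carbamate (racemic) | OCC(O)CC#CC(=C)CCNC(=O)OC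
F5 | step 11 | methyl [(4Z)-7,8-dihydroxy-3-methylideneoct-4-en-1-yl]carbamate (racemic) | OCC(O)C/C=C\C(=C)CCNC(=O)OC
F6 | step 4 | (1E)-1-iodopenta-1,4-diene | C=CC/C=C/I
F7 | step 4 | {2-(1-ethoxy-2-methyl-1-oxopropan-2-yl)-1,3-thiazol-4-yl}methylzinc chloride | CCOC(=O)C(C)(C)c1nc(C[Zn]Cl)cs1
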